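**The bench.** 4 questions stand on this flask, which you take over while it runs. The charge, the readings so far and the options are here.

- blue: starting material 0.10 M; second substrate 0.20 M; free enzyme 50 µM; temperature 37 °C; the very flask that is asked about, followed so far
- flask: starting material 0.10 M; second substrate 0.200 M; free enzyme 50 µM; temperature 37 °C; time 12 min

blue run (percent of the starting material charged)

| time / min | target / % | starting material / % |
|---|---|---|
| 0.833 | 26.4 | 72.0 |
| 2.00 | 42.5 | 36.1 |
| 4.00 | 43.7 | 10.0 |
| 10.0 | 34.8 | 1.1 |

(each reading ± 1 percentage point)

- beta: at 12 min add free enzyme, 50.0% of the amount charged, then wait 4.0 min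
- zeta: at 12 min add second substrate, 50.0% of the amount charged, then wait 4.0 min
- theta: at 12 min raise the temperature by 20 K, then wait 4.0 min
- delta: change nothing and wait 4.0 min more
- epsilon: at 12 min take out 90% of the first product then present, then wait 4.0 min

- target, in percent of the starting material first charged, at 12 min
- the remedy with the largest gain of target, or "none" below 2 percentage points (beta / zeta / theta / delta / epsilon / none)
- target present, in percent of the starting material first charged, after theta
- target present, in percent of the starting material first charged, after epsilon

- additions bring no volume worth counting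
- the analysis behind the earlier runs scatters by 1 percentage point, standard deviation
- the earlier runs do not show what temperature does; that part of a forecast is a guess

**The share.** Watch one number, s: target as a share of the starting material that has reacted. In this flask it reads 94.3% at 0.833 min, 66.5% at 2.00 min, 48.6% at 4.00 min and 35.2% at 10.0 min. So something unseen takes target, and the fall flattens. I solve both ends and join them: early s is near one, and late it rests on a floor, which I set at the last reading. Between them I let the excess over the floor halve in a fixed time h = 1.63 min, the settling half-time.

**When you come.** In this flask h is much shorter than 12 min, so target then follows a balance with its unseen partner rather than the speed of making it, which is thermodynamic control. My floor may still stand 1 percentage point high. Starting material halves in 1.08 min, so hardly any remains, 0.305%. I expect target near 35.1%.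

**Hands off.** Leave enzyme, second substrate and first product alone: I expect none of them to gain 2 points, and epsilon to stay at my 35.1%. Heat might shift the floor, but the runs don't show it, so theta is my guess for best, and I put no number on the target after it.

**The result.** The forecast gives 33%, best none, 24% after theta and 25% after epsilon, reasoning “No feed remains to make more target”; it parts from me on the remedy, by 10 points on epsilon and by 2.1 points on the target at 12 min.

The flask gives 32.4%, best theta with a gain of 9.7 points, 42.1% after theta and 32.3% after epsilon.

    free enzyme → unfolded enzyme (k = 3.10 × 10⁻⁴ s⁻¹, Ea = 240 kJ mol⁻¹)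
    starting material + free enzyme ⇌ first complex (K = 5.70 M⁻¹, k = 74000 M⁻¹ s⁻¹, Ea = 15.0 kJ mol⁻¹, ΔH = 8.00 kJ mol⁻¹)
    first complex ⇌ loaded enzyme + first product (K = 0.270 M, k = 57.0 s⁻¹, Ea = 68.0 kJ mol⁻¹, ΔH = −20.0 kJ mol⁻¹)
    second substrate + loaded enzyme ⇌ second complex (K = 28.0 M⁻¹, k = 12000 M⁻¹ s⁻¹, Ea = 14.0 kJ mol⁻¹, ΔH = −90.0 kJ mol⁻¹)
    second complex → free enzyme + target (k = 48.0 s⁻¹, Ea = 54.0 kJ mol⁻¹)
    target ⇌ isomer of the product (K = 2.10, k = 0.00800 s⁻¹, Ea = 80.0 kJ mol⁻¹, ΔH = −18.0 kJ mol⁻¹)
    (constants at 37 °C)

**Earlier reading.** My figure stands 2.7 points above the flask's target. From h, the excess left at 12 min is 0.45 points, and the flask holds 32.3% at 120 min. Now read the same flask at 5.0 min. There h gives s = 43.9%, and the halving of starting material leaves 5.26%, so I reckon target at 41.6%. That flask holds 39.9%.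

The runs stem from a simulated flask on assumed constants; noise was put on by code.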